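The isoflavone is cut at C4–C4a. Carbonyl carbon C4 sits on C4a of a phloroglucinol-type A ring. In the open 3,5-dimethoxyphenyl enol ether the two carbons flanking C8a (future C4a and C8) are symmetry-equivalent, and each is activated by three oxygens. One intramolecular Friedel–Crafts acylation of a 2-aryl-3-aryloxyacrylic acid therefore closes the pyranone C ring without a regiochemical question. The precursor already holds O1–C2=C3, the B ring and a 3'-bromine. That bromine later becomes the side chain through an arylacetaldehyde and a ligand-controlled isopropenyl addition that sets the R carbinol. The phenols travel as acetates, so the final deprotection is basic and spares the allylic alcohol.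

Key step: step 6

Remarks on the chemistry (assumptions)
- Alkene geometry: the enol tosylate, the aryloxyacrylate ester and the acid made from it are drawn as E isomers (oxygen substituent trans to the carboxyl carbon), as expected for this sequence and for β-alkoxyacrylates in general. The E acid cannot cyclise, so the cyclisation-competent Z acid is listed as an intermediate formed in the flask in step 6, and any Z share formed earlier does no harm.
- Ligand sense in step 11: both antipodes of the ligand are available from the (R)- or (S)-amino alcohol. The route is written for the antipode that delivers the isopropenyl group to the Si face of the aldehyde, to be assigned in a trial run by chiral HPLC and MTPA ester analysis.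

Step 1
Reactants: 1 3-bromo-4-methoxyphenylacetic acid
Product: 2 methyl 2-(3-bromo-4-methoxyphenyl)acetate
Conditions: MeOH, H2SO4 (cat.), reflux
Reagents that add atoms: methanol, CO
Why: Fischer esterification, in which excess methanol shifts the acid-catalysed equilibrium to the ester and leaves the benzylic CH2 as the only acidic site for the next step.

Step 2
Reactants: 2 methyl 2-(3-bromo-4-methoxyphenyl)acetate; 3 methyl formate
Product: 4 methyl (Z)-2-(3-bromo-4-methoxyphenyl)-3-hydroxyacrylate (chelated enol of the α-formyl ester)
Conditions: NaH, HCO2Me (excess), THF, 0 °C to rt; then cold 1 M HCl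
Reagents that add atoms: none
Why: Crossed Claisen condensation (α-formylation) with a formate that cannot enolise; deprotonation of the β-oxo ester makes it irreversible, and acidification should give the hydrogen-bonded Z enol.

Step 3
Reactants: 4 methyl (Z)-2-(3-bromo-4-methoxyphenyl)-3-hydroxyacrylate
Product: 5 methyl (E)-2-(3-bromo-4-methoxyphenyl)-3-(tosyloxy)acrylate
Conditions: TsCl, N-methylimidazole, Et3N, CH2Cl2, 0 °C to rt
Reagents that add atoms: p-toluenesulfonyl chloride, Cc1ccc(cc1)S(=O)(=O)Cl
Why: O-sulfonylation of the enol by the N-tosylimidazolium salt formed in the flask; with an amine base and no chelating cation the open enolate reacts, which should give the E enol tosylate.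

Step 4
Reactants: 5 methyl (E)-2-(3-bromo-4-methoxyphenyl)-3-(tosyloxy)acrylate; 6 3,5-dimethoxyphenol
Product: 7 methyl (E)-2-(3-bromo-4-methoxyphenyl)-3-(3,5-dimethoxyphenoxy)acrylate
Conditions: K2CO3, DMF, rt
Reagents that add atoms: none
Why: Vinylic nucleophilic substitution by addition–elimination (oxa-Michael addition, then loss of tosylate), in which the unhindered CH terminus of the acrylate is the preferred electrophilic site, the polar aprotic medium favours O- over C-attack of the phenoxide, and the stabilised carbanion relaxes to the E product.

Step 5
Reactants: 7 methyl (E)-2-(3-bromo-4-methoxyphenyl)-3-(3,5-dimethoxyphenoxy)acrylate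
Product: 8 (E)-2-(3-bromo-4-methoxyphenyl)-3-(3,5-dimethoxyphenoxy)acrylic acid
Conditions: LiOH, THF–H2O, 0 °C to rt; then cold 1 M HCl to pH 3
Reagents that add atoms: lithium hydroxide, [Li+].[OH-]
Why: Saponification (acyl–oxygen cleavage) run cold and without alcohol cosolvent, so that no alkoxide can exchange the aryloxy group, and once the carboxylate has formed the alkene is no longer an acceptor.

Step 6
Reactants: 8 (E)-2-(3-bromo-4-methoxyphenyl)-3-(3,5-dimethoxyphenoxy)acrylic acid
Product: 10 3'-bromo-5,7,4'-trimethoxyisoflavone, via (Z)-acrylic acid 9 (not isolated)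
Conditions: Eaton's reagent (P2O5 in MeSO3H), dilute, rt to 45 °C; then ice
Reagents that add atoms: none
Why: In the strongly acidic, water-binding medium the push–pull alkene is protonated at the carboxyl oxygen (or at C3), which gives an O1=C2 oxocarbenium form with a freely rotating C2–C3 bond, so E acid 8 and Z acid 9 interconvert and only 9, whose aryloxy group lies cis to the carboxyl group, is drained. P2O5/MeSO3H converts the carboxyl group of 9 into a mixed anhydride or acylium ion, the ring carbon ortho to O1 attacks it (SEAr), and loss of the proton forms C4–C4a. The closest known reaction type is the intramolecular Friedel–Crafts acylation of 3-aryloxyacrylic acids to chromones, applied here to a 2-aryl member. The pyranone ring closes in a 6-exo mode at the acyl carbon, with the C=O bond outside the new ring and the arene bond C4a–C8a inside it, and no stereocentre is formed. The step needs ortho regioselectivity and chemoselectivity for the A ring: the two ortho carbons are equivalent by the symmetry of the 3,5-dimethoxyphenoxy group and each is ortho, ortho and para to an oxygen donor, the para carbon cannot be reached, and attack by the brominated B ring would require a four-membered ring. Dilution and the anhydrous medium hold back intermolecular acylation and hydrolysis of the enol ether.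

Step 7
Reactants: 10 3'-bromo-5,7,4'-trimethoxyisoflavone
Product: 11 3'-bromogenistein (3-(3-bromo-4-hydroxyphenyl)-5,7-dihydroxy-4H-chromen-4-one)
Conditions: BBr3 (excess), CH2Cl2, −78 °C to rt; then ice-water
Reagents that add atoms: none
Why: Lewis acid mediated aryl methyl ether cleavage, in which BBr3 binds each ether oxygen and bromide removes the methyl group by SN2 (5-OMe first, by chelation to C4=O), while the aryl bromide and the pyranone are inert.

Step 8
Reactants: 11 3'-bromogenistein
Product: 12 3'-bromogenistein 5,7,4'-triacetate
Conditions: Ac2O, pyridine, DMAP (cat.), rt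
Reagents that add atoms: acetic anhydride, CC(=O)OC(C)=O
Why: Exhaustive O-acylation with nucleophilic catalysis, which also caps the hydrogen-bonded 5-OH without forcing and installs groups that can be removed at the end without acid.

Step 9
Reactants: 12 3'-bromogenistein 5,7,4'-triacetate; 13 allyltributylstannane
Product: 14 3'-allylgenistein 5,7,4'-triacetate
Conditions: Pd(PPh3)4 (cat.), toluene (degassed), 100 °C
Reagents that add atoms: none
Why: Stille cross-coupling, in which oxidative addition into the only C–Br bond, allyl transfer from tin and reductive elimination run under neutral conditions that leave aryl acetates intact.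

Step 10
Reactants: 14 3'-allylgenistein 5,7,4'-triacetate
Product: 16 3'-(2-oxoethyl)genistein 5,7,4'-triacetate, via vicinal diol 15 (not isolated)
Conditions: OsO4 (cat.), NaIO4, 2,6-lutidine, dioxane–H2O, rt
Reagents that add atoms: osmium tetroxide (oxygen carrier), O=[Os](=O)(=O)=O; sodium periodate (terminal oxygen source), [Na+].[O-]I(=O)(=O)=O
Why: Lemieux–Johnson oxidation, in which osmium dihydroxylates the terminal alkene far faster than the electron-poor trisubstituted C2=C3 bond, periodate cleaves the diol at once, and 2,6-lutidine keeps the medium near neutral for the acetates.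

Step 11
Reactants: 16 3'-(2-oxoethyl)genistein 5,7,4'-triacetate; 17 2-bromopropene
Product: 18 3'-[(2R)-2-hydroxy-3-methylbut-3-enyl]genistein 5,7,4'-triacetate
Conditions: CrCl2 (cat.), chiral oxazoline–sulfonamide ligand, proton sponge, NiCl2·(2,9-dimethyl-1,10-phenanthroline) (cat.), Mn, Cp2ZrCl2, LiCl, MeCN, rt
Reagents that add atoms: none
Why: Catalytic asymmetric Nozaki–Hiyama–Kishi reaction, in which nickel activates the C–Br bond, the alkenyl group passes to chromium(III), the non-basic organochromium adds only to the aldehyde (not to esters or the pyranone, and without enolisation), and the chiral ligand on chromium shields the Re face so that Si-face attack sets the carbinol carbon as R.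

Step 12
Reactants: 18 3'-[(2R)-2-hydroxy-3-methylbut-3-enyl]genistein 5,7,4'-triacetate
Product: 19 3'-[(2R)-2-hydroxy-3-methylbut-3-enyl]genistein (target)
Conditions: K2CO3, MeOH, 0 °C to rt; then cold 1 M HCl to pH 5–6
Reagents that add atoms: none
Why: Base-mediated transesterification (methanolysis) of activated aryl acetates, which also removes any acetyl group that has wandered to the secondary oxygen, cannot touch the carbinol stereocentre, and avoids the acid that could drive the 4'-OH to cyclise onto the allylic alcohol side chain.

Compound list
1 | 3-bromo-4-methoxyphenylacetic acid | COc1ccc(CC(=O)O)cc1Br | starting material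
2 | methyl 2-(3-bromo-4-methoxyphenyl)acetate | COC(=O)Cc1ccc(OC)c(Br)c1 | intermediate
3 | methyl formate | COC=O | starting material
4 | methyl (Z)-2-(3-bromo-4-methoxyphenyl)-3-hydroxyacrylate | O/C=C(\C(=O)OC)c1ccc(OC)c(Br)c1 | intermediate
5 | methyl (E)-2-(3-bromo-4-methoxyphenyl)-3-(tosyloxy)acrylate | Cc1ccc(cc1)S(=O)(=O)O/C=C(/C(=O)OC)c1ccc(OC)c(Br)c1 | intermediate
6 | 3,5-dimethoxyphenol | COc1cc(O)cc(OC)c1 | starting material
7 | methyl (E)-2-(3-bromo-4-methoxyphenyl)-3-(3,5-dimethoxyphenoxy)acrylate | COc1cc(OC)cc(O/C=C(/C(=O)OC)c2ccc(OC)c(Br)c2)c1 | intermediate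
8 | (E)-2-(3-bromo-4-methoxyphenyl)-3-(3,5-dimethoxyphenoxy)acrylic acid | COc1cc(OC)cc(O/C=C(/C(=O)O)c2ccc(OC)c(Br)c2)c1 | intermediate
9 | (Z)-2-(3-bromo-4-methoxyphenyl)-3-(3,5-dimethoxyphenoxy)acrylic acid (formed in the flask, not isolated) | COc1cc(OC)cc(O/C=C(\C(=O)O)c2ccc(OC)c(Br)c2)c1 | intermediate
10 | 3'-bromo-5,7,4'-trimethoxyisoflavone | COc1cc(OC)c2c(c1)occ(-c1ccc(OC)c(Br)c1)c2=O | intermediate
11 | 3'-bromogenistein | Oc1cc(O)c2c(c1)occ(-c1ccc(O)c(Br)c1)c2=O | intermediate
12 | 3'-bromogenistein 5,7,4'-triacetate | CC(=O)Oc1cc(OC(C)=O)c2c(c1)occ(-c1ccc(OC(C)=O)c(Br)c1)c2=O | intermediate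
13 | allyltributylstannane | C=CC[Sn](CCCC)(CCCC)CCCC | starting material
14 | 3'-allylgenistein 5,7,4'-triacetate | C=CCc1cc(-c2coc3cc(OC(C)=O)cc(OC(C)=O)c3c2=O)ccc1OC(C)=O | intermediate
15 | 3'-(2,3-dihydroxypropyl)genistein 5,7,4'-triacetate (racemic, stereocentre lost again on cleavage, not isolated) | OCC(O)Cc1cc(-c2coc3cc(OC(C)=O)cc(OC(C)=O)c3c2=O)ccc1OC(C)=O | intermediate
16 | 3'-(2-oxoethyl)genistein 5,7,4'-triacetate | O=CCc1cc(-c2coc3cc(OC(C)=O)cc(OC(C)=O)c3c2=O)ccc1OC(C)=O | intermediate
17 | 2-bromopropene | C=C(C)Br | starting material
18 | 3'-[(2R)-2-hydroxy-3-methylbut-3-enyl]genistein 5,7,4'-triacetate | C=C(C)[C@H](O)Cc1cc(-c2coc3cc(OC(C)=O)cc(OC(C)=O)c3c2=O)ccc1OC(C)=O | intermediate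
19 | 5,7-dihydroxy-3-{4-hydroxy-3-[(2R)-2-hydroxy-3-methylbut-3-en-1-yl]phenyl}-4H-chromen-4-one | C=C(C)[C@H](O)Cc1cc(-c2coc3cc(O)cc(O)c3c2=O)ccc1O | target

Total step count: 12
Longest linear sequence: 12 steps (1 to 19)

Steps most likely to fail

1. Step 6. The E-to-Z equilibration may be slower than acid-induced cleavage of the O1–C2 enol ether bond followed by recombination through carbon (Pechmann-type condensation), or slower than intermolecular acylation. The fallback inserts C2 last instead of closing C4–C4a last. It sets out from 1 and 6. Heating both in BF3·OEt2 at about 85 °C (Friedel–Crafts/Fries acylation, directed ortho to the phenol OH by chelation) should give the deoxybenzoin 2-(3-bromo-4-methoxyphenyl)-1-(2-hydroxy-4,6-dimethoxyphenyl)ethanone F1. Heating this with DMF dimethyl acetal in toluene adds the C2 carbon and closes the pyranone in the same operation. The fallback comes back to the route at 10.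

2. Step 11. Facial selectivity may be poor with an α-unbranched arylacetaldehyde, and aldehyde may be lost by enolisation and self-condensation during a slow catalytic turnover. The fallback separates C–C bond formation from stereocontrol. It sets out from 16. A ligand-free stoichiometric Nozaki–Hiyama–Kishi reaction with 17 (CrCl2, NiCl2 cat., DMF, rt) should give the racemic alcohol rac-3'-(2-hydroxy-3-methylbut-3-enyl)genistein 5,7,4'-triacetate F2. Sharpless kinetic resolution follows (Ti(OiPr)4, L-(+)-diisopropyl tartrate, t-BuOOH about 0.6 equiv, 4 Å molecular sieves, CH2Cl2, −20 °C). With L-(+)-tartrate the S carbinol (priority OH > alkenyl > CH2Ar) is the fast-reacting enantiomer. It is epoxidised to the erythro epoxy alcohol 3'-{(2S)-2-hydroxy-2-[(2R)-2-methyloxiran-2-yl]ethyl}genistein 5,7,4'-triacetate F3, which is removed by chromatography. The unreacted R alcohol is 18, where the fallback comes back to the route.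

3. Step 5. Hydroxide may add to the β-carbon (future C2) and expel the aryloxide instead of attacking the hindered, push–pull deactivated ester carbonyl. The fallback switches from acyl–oxygen to alkyl–oxygen cleavage, so that no oxygen nucleophile is present. It sets out from 7. Anhydrous LiI in refluxing ethyl acetate removes the ester methyl group by SN2 attack of iodide on carbon, any addition of iodide to the alkene being reversible and unproductive. Acidification frees the acid, and the fallback comes back to the route at 8. It makes no new compound (F0).

Further compounds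
F1 | step 6 | 2-(3-bromo-4-methoxyphenyl)-1-(2-hydroxy-4,6-dimethoxyphenyl)ethanone | COc1cc(O)c(C(=O)Cc2ccc(OC)c(Br)c2)c(OC)c1
F2 | step 11 | rac-3'-(2-hydroxy-3-methylbut-3-enyl)genistein 5,7,4'-triacetate | C=C(C)C(O)Cc1cc(-c2coc3cc(OC(C)=O)cc(OC(C)=O)c3c2=O)ccc1OC(C)=O
F3 | step 11 | 3'-{(2S)-2-hydroxy-2-[(2R)-2-methyloxiran-2-yl]ethyl}genistein 5,7,4'-triacetate | C[C@@]1(CO1)[C@@H](O)Cc1cc(-c2coc3cc(OC(C)=O)cc(OC(C)=O)c3c2=O)ccc1OC(C)=O
F0 | step 5 | none | none
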